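Wednesday's run and Tuesday's differ in reagent, 0.020 M against 0.080 M. Averaged over the readings, substrate falls from 20.4% to 7.40% and target rises from 10.0% to 22.6%, yet the unread gap stays at 69.6% and 70.0%.

| setting | Wednesday's | Tuesday's | flask |
|---|---|---|---|
| substrate | 0.050 M | 0.050 M | 0.050 M |
| reagent | 0.020 M | 0.080 M | 0.0400 M |
| remark | run made earlier | run made earlier |  |
| time |  |  | 10 d |

| run | time / d | substrate / % | target / % |
|---|---|---|---|
| Wednesday's | 1.04 | 21 | 9 |
| Wednesday's | 1.67 | 20 | 11 |
| Wednesday's | 3.00 | 21 | 8 |
| Wednesday's | 6.00 | 20 | 13 |
| Wednesday's | 12.0 | 20 | 9 |
| Tuesday's | 2.50 | 6 | 22 |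
| Tuesday's | 5.00 | 8 | 25 |
| Tuesday's | 8.00 | 6 | 23 |
| Tuesday's | 10.0 | 7 | 21 |
| Tuesday's | 12.0 | 10 | 22 |

(readings scatter by 1.5 percentage points)

1. why nothing more happens at 10 d, or that something still does (it is still moving / the reagent has run out first / all of the substrate has reacted / forward and back rates have come level)
2. conversion of substrate at 10 d
3. amount of target at 10 d, in percent of the substrate charged
4. amount of isomer of the product at 10 d, in percent of the substrate charged

- what has gone from substrate into another species counts as reacted, even if it can come back
- the reaction counts as stopped when no species that holds the substrate changes by six tenths of a point or more over the second half of the time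

Is anything still moving at the asked time? I see no trend beyond the scatter from the first readings on, at 1.04 d and 2.50 d, and 10 d comes later. So I reckon a balance, with forward and back rates level.

Is the gap simply isomer? Not if one reagent goes with one substrate, which is my assumption. In Wednesday's run 79.6% of the substrate had reacted, more than the 40.0% that its reagent matches one to one. So I split the gap into isomer, at a fixed ratio to target, and an unseen form without reagent, at a fixed ratio to substrate. The two runs give 2.36 and 2.26.

What do you carry over? The target quotient Kq, an apparent equilibrium constant: target over substrate, divided by free reagent. Tuesday's run has 0.0420 M free, which gives Kq = 72.6 L mol⁻¹.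

And Wednesday's run? Its free reagent comes to 0.00321 M, a small difference of readings, and on that it reads 153 L mol⁻¹, so I lean on Tuesday's.

Your flask? Solving the balance on 0.0400 M of reagent, 51.6% of the substrate goes to target and isomer. That makes target 15.4%, isomer 36.2% and conversion 85.1%.

The forecast agrees with this reckoning on the ending, forward and back rates have come level, and differs in the numbers: conversion 92.5%, target 22.5%, isomer 70%. Its ground: “I expect Tuesday's composition, with a slight allowance”.

The flask gives: forward and back rates have come level, conversion 86.2%, target 15.7%, isomer 34.7%, with dormant form at 35.8%.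

    substrate + reagent ⇌ target (K = 77.0 L mol⁻¹, k = 0.0610 L mol⁻¹ s⁻¹)
    substrate + reagent ⇌ isomer of the product (K = 170 L mol⁻¹, k = 0.0240 L mol⁻¹ s⁻¹)
    substrate ⇌ dormant form (K = 2.60, k = 5.00 × 10⁻⁵ s⁻¹)

Target stands at 15.7% because its way back to substrate and reagent holds it there: the same flask without that way back gives 80.0%. On this flask's 14% of substrate and 0.0148 M of free reagent, Kq gives 14.8% target. The neighbour charged with 0.010 M of reagent ends with 23.6% of substrate and 26% of its reagent, for which Kq gives 4.38%. That neighbour holds 4.64% of target.

Readings and results are simulated from invented constants; scatter was added.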